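**Retrosynthetic overview**
1. Feature: ring A has oxygen on C5, C7 and C8a and the C4 acyl carbon on C4a, so it is an acylphloroglucinol. The chain C5–C6–C7–C8–C8a–C4a–C4–C3–C2 is a folded polyketide, and its C8a oxygen lies within reach of C2.
2. Last disconnections: the O–S bond at 7-O and the benzyl ethers at 3-O and 4'-O lead back to 3,4'-di-O-benzylkaempferol, in which 7-OH is the only free phenol not hydrogen-bonded to the C4 carbonyl.
3. Key disconnection: C4a–C5 (ring A) and O1–C2 (ring C) are cut together. This unfolds the flavone to a 6-(2,4-dioxobutyl)-4-hydroxy-2-pyranone, whose lactone stores the C5–C8a end of the chain and is opened by methoxide before the fold.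
4. The pyranone is cut at C2–C3 (trianion plus the Weinreb amide of 4-benzyloxybenzoic acid) and at C4–C4a (triacetic acid lactone dianion plus methyl benzyloxyacetate).
5. Ring order: ring B and the sacrificial pyranone ring are bought; ring A and then ring C are closed in one flask.

Key step: step 4

Assumption: the target is taken in the hydrogen sulfate form that is drawn. An aryl hydrogen sulfate hydrolyses under its own acidity, so the sulfate is carried as its potassium salt and the acid form is released cold in the last operation.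

Step 1
Reactants: 1 triacetic acid lactone (4-hydroxy-6-methyl-2H-pyran-2-one); 2 methyl 2-(benzyloxy)acetate
Product: 4 6-[3-(benzyloxy)-2-oxopropyl]-4-hydroxy-2H-pyran-2-one, via dilithio dianion 3 (not isolated)
Conditions: 1 (2 equiv), LiN(iPr)2 (4.2 equiv, commercial solution), THF–DMPU, −78 to −20 °C; 2 (1 equiv), −78 to 0 °C; 2 M HCl
Reagents that add atoms: none
Why: Crossed Claisen-type C-acylation of a dianion forms C4–C4a, because the second charge sits on the C6 methyl carbon, which is far more nucleophilic than the delocalised 4-oxidopyranone, and the second equivalent of the cheap dianion takes up the acidic C4a proton of the product, so no free amide base remains to enolise ester 2.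

Step 2
Reactants: 5 4-(benzyloxy)benzoyl chloride
Product: 6 4-(benzyloxy)-N-methoxy-N-methylbenzamide
Conditions: MeNHOMe·HCl (1.1 equiv), Et3N (2.2 equiv), CH2Cl2, 0 °C to rt
Reagents that add atoms: N,O-dimethylhydroxylamine hydrochloride, CNOC.Cl
Why: N-acylation of the hydroxylamine by an acid chloride (Weinreb amide formation) is fast and leaves the aryl benzyl ether untouched.

Step 3
Reactants: 4 6-[3-(benzyloxy)-2-oxopropyl]-4-hydroxy-2H-pyran-2-one; 6 4-(benzyloxy)-N-methoxy-N-methylbenzamide
Product: 8 6-{3-(benzyloxy)-4-[4-(benzyloxy)phenyl]-2,4-dioxobutyl}-4-hydroxy-2H-pyran-2-one (racemic), via trilithio trianion 7 (not isolated)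
Conditions: LiN(iPr)2 (3.3 equiv, commercial solution), THF, −78 to 0 °C; 6 (1.05 equiv), −78 to −10 °C; poured into cold 1 M HCl
Reagents that add atoms: none
Why: Terminal C-acylation of a polyanion with a Weinreb amide forms C2–C3, because the last-formed and least stabilised carbanion at C3 reacts first, the amide releases the ketone only on the acid quench so the acidic product cannot protonate unreacted trianion, and the new C3 centre is racemic, enolisable and erased in step 4.

Step 4
Reactants: 8 6-{3-(benzyloxy)-4-[4-(benzyloxy)phenyl]-2,4-dioxobutyl}-4-hydroxy-2H-pyran-2-one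
Product: 11 3,4'-di-O-benzylkaempferol (3-(benzyloxy)-2-[4-(benzyloxy)phenyl]-5,7-dihydroxy-4H-chromen-4-one), via tetraketo ester 9 (not isolated), via acylphloroglucinol diketone 10 (not isolated)
Conditions: Mg(OMe)2 (6 equiv, commercial solution), dry MeOH, argon, reflux; cool, HCl in MeOH to pH 1, 50 °C
Reagents that add atoms: none
Why: Methoxide first opens the lactone at C5, because the exocyclic carbon C4a cannot reach C5 across the flat, intact pyranone (that would need an oxygen-bridged bicyclo[3.1.1]heptadiene adduct); this gives the magnesium-chelated tetraketo ester 9, whose C8a enolate oxygen is the former ring oxygen. After bond rotation the C8a/C4 enolate attacks the ester carbon C5 through C4a and expels methoxide, a Dieckmann-type intramolecular Claisen condensation (6-exo-trig at the ester, enolate exo) that forms C4a–C5, and tautomerisation of the cyclohexanetrione gives ring A as phloroglucinol 10. On acidification either of the two equivalent ortho hydroxyls adds to the C2 aryl ketone (6-exo-trig hemiketalisation) and loss of water forms O1–C2 and ring C; the symmetry of ring A makes both directions give 11, and the racemic C3 centre becomes sp2, so no stereocentre is created. The closest known reaction types are the magnesium alkoxide induced conversion of 6-(2-oxoalkyl)-4-hydroxy-2-pyranones into acylphloroglucinols and the acid cyclodehydration of o-hydroxyaryl 1,3-diketones that ends a Baker–Venkataraman flavone synthesis. The step needs Claisen folding to beat the aldol folds (C6 onto C4, C8 onto C2, C3 onto C7) and retro-Claisen loss of the aroyl group: excess anhydrous Mg(OMe)2 holds all four ketones as chelated enolates, so the ester carbon C5 is the only electrophile left, and C4a is the only carbanion that reaches it through a six-membered ring (C8 would give a four-membered and C3 an eight-membered ring).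

Step 5
Reactants: 11 3,4'-di-O-benzylkaempferol
Product: 13 potassium 3,4'-di-O-benzylkaempferol 7-sulfate, via pyridinium sulfate salt 12 (not isolated)
Conditions: SO3·pyridine (2 equiv), dry pyridine, rt; aq KHCO3 to pH 8, evaporation, C18 silica (H2O–MeOH)
Reagents that add atoms: sulfur trioxide–pyridine complex, [O-]S(=O)(=O)[n+]1ccccc1; potassium hydrogen carbonate, [K+].OC([O-])=O
Why: O-sulfation of a phenol with an amine–SO3 complex should take the 7-hydroxyl, the most acidic and only unhindered phenol, while the 5-hydroxyl is held in its hydrogen bond to the C4 carbonyl, and the exchange to potassium removes pyridine, which would slow the Pd/C hydrogenolysis of aryl benzyl ethers.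

Step 6
Reactants: 13 potassium 3,4'-di-O-benzylkaempferol 7-sulfate
Product: 15 kaempferol 7-O-sulfate (hydrogen sulfate form), via potassium kaempferol 7-sulfate 14 (not isolated)
Conditions: H2 (1 atm), 10% Pd/C, MeOH–THF–H2O, rt; filter; 0.1 M HCl (1.0 equiv), 0 °C, C18 cartridge, freeze-drying
Reagents that add atoms: none
Why: Catalytic hydrogenolysis at one atmosphere cleaves both benzyl ethers and should leave the aryl sulfate salt and the conjugated C2–C3 double bond of the flavonol intact, and the cold metathesis with one equivalent of HCl then releases the hydrogen sulfate before acid-catalysed S–O hydrolysis can set in.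

**Compound list**
1 | triacetic acid lactone (4-hydroxy-6-methyl-2H-pyran-2-one) | CC1=CC(O)=CC(=O)O1 | starting material
2 | methyl 2-(benzyloxy)acetate | COC(=O)COCc1ccccc1 | starting material
3 | dilithio dianion of 1 (4-oxide and C6-methyl carbanion) | [Li+].[Li+].[CH2-]C1=CC([O-])=CC(=O)O1 | intermediate (not isolated)
4 | 6-[3-(benzyloxy)-2-oxopropyl]-4-hydroxy-2H-pyran-2-one | O=C(CC1=CC(O)=CC(=O)O1)COCc1ccccc1 | intermediate
5 | 4-(benzyloxy)benzoyl chloride | O=C(Cl)c1ccc(OCc2ccccc2)cc1 | starting material
6 | 4-(benzyloxy)-N-methoxy-N-methylbenzamide | CON(C)C(=O)c1ccc(OCc2ccccc2)cc1 | intermediate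
7 | trilithio trianion of 4 (4-oxide, C4a and C3 carbanions) | [Li+].[Li+].[Li+].O=C([CH-]C1=CC([O-])=CC(=O)O1)[CH-]OCc1ccccc1 | intermediate (not isolated)
8 | 6-{3-(benzyloxy)-4-[4-(benzyloxy)phenyl]-2,4-dioxobutyl}-4-hydroxy-2H-pyran-2-one (racemic, enolisable C3) | O=C(CC1=CC(O)=CC(=O)O1)C(OCc1ccccc1)C(=O)c1ccc(OCc2ccccc2)cc1 | intermediate (key-step precursor)
9 | methyl 8-(benzyloxy)-9-[4-(benzyloxy)phenyl]-3,5,7,9-tetraoxononanoate (present as magnesium chelate, drawn as the neutral ligand, racemic) | COC(=O)CC(=O)CC(=O)CC(=O)C(OCc1ccccc1)C(=O)c1ccc(OCc2ccccc2)cc1 | intermediate (not isolated)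
10 | 2-(benzyloxy)-1-[4-(benzyloxy)phenyl]-3-(2,4,6-trihydroxyphenyl)propane-1,3-dione (racemic) | O=C(c1ccc(OCc2ccccc2)cc1)C(OCc1ccccc1)C(=O)c1c(O)cc(O)cc1O | intermediate (not isolated)
11 | 3,4'-di-O-benzylkaempferol | O=c1c(OCc2ccccc2)c(-c2ccc(OCc3ccccc3)cc2)oc2cc(O)cc(O)c12 | intermediate (key-step product)
12 | pyridinium 3,4'-di-O-benzylkaempferol 7-sulfate | O=c1c(OCc2ccccc2)c(-c2ccc(OCc3ccccc3)cc2)oc2cc(OS(=O)(=O)[O-])cc(O)c12.c1cc[nH+]cc1 | intermediate (not isolated)
13 | potassium 3,4'-di-O-benzylkaempferol 7-sulfate | O=c1c(OCc2ccccc2)c(-c2ccc(OCc3ccccc3)cc2)oc2cc(OS(=O)(=O)[O-])cc(O)c12.[K+] | intermediate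
14 | potassium kaempferol 7-sulfate | O=c1c(O)c(-c2ccc(O)cc2)oc2cc(OS(=O)(=O)[O-])cc(O)c12.[K+] | intermediate (not isolated)
15 | kaempferol 7-O-sulfate (no stereocentre) | O=c1c(O)c(-c2ccc(O)cc2)oc2cc(OS(=O)(=O)O)cc(O)c12 | target

**Step count:** 6 steps in total. The longest linear sequence is 5 steps (steps 1, 3, 4, 5, 6; the branch through step 2 is equally long).

**Steps most likely to fail**

Step 4.
- What may go wrong: misfolding by aldol condensation onto ketones that are not fully enolised; retro-Claisen cleavage of the C2–C3 bond of the 2-alkoxy-1,3-diketone by methoxide; sluggish methanolysis of the anionic pyranone.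
- Fallback: it takes the C2 ketone out of the folding substrate, sets out from 4 (with 5) and comes back at 11.
- Pyranone 4 has an opened chain one ketone shorter, so it has a single aldol competitor and no cleavable 1,3-diketone. It is folded with Mg(OMe)2 in MeOH to 2-(benzyloxy)-1-(2,4,6-trihydroxyphenyl)ethan-1-one F1.
- Acid chloride 5 in pyridine aroylates all three phenols to 2-[(benzyloxy)acetyl]benzene-1,3,5-triyl tris[4-(benzyloxy)benzoate] F2.
- KOH in pyridine moves one ortho aroyl group onto the ketone α-carbon (Baker–Venkataraman rearrangement). This gives 4-{2-(benzyloxy)-3-[4-(benzyloxy)phenyl]-3-oxopropanoyl}-5-hydroxybenzene-1,3-diyl bis[4-(benzyloxy)benzoate] F3.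
- AcOH with catalytic H2SO4 closes ring C to 3-(benzyloxy)-2-[4-(benzyloxy)phenyl]-4-oxo-4H-chromene-5,7-diyl bis[4-(benzyloxy)benzoate] F4.
- K2CO3 in MeOH–THF removes the two remaining aroyl esters and gives 11.

Step 3.
- What may go wrong: incomplete third deprotonation next to the benzyloxy group; proton transfer in place of acyl transfer; base-induced fragmentation of the N-methoxy amide.
- Fallback: it avoids the trianion and forms C4–C4a last, sets out from 2 and comes back at 8.
- Ester 2 is enolised with LiN(iPr)2 at −78 °C and added to commercial 4-(benzyloxy)benzaldehyde (aldol addition). This gives methyl 2-(benzyloxy)-3-[4-(benzyloxy)phenyl]-3-hydroxypropanoate F5 as a mixture of racemic diastereomers, both centres being erased later.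
- Et3SiCl and imidazole give methyl 2-(benzyloxy)-3-[4-(benzyloxy)phenyl]-3-[(triethylsilyl)oxy]propanoate F6.
- Dianion 3, made as in step 1, is acylated by this ester (buffered quench) to 6-{3-(benzyloxy)-4-[4-(benzyloxy)phenyl]-2-oxo-4-[(triethylsilyl)oxy]butyl}-4-hydroxy-2H-pyran-2-one F7.
- AcOH–THF–H2O frees 6-{3-(benzyloxy)-4-[4-(benzyloxy)phenyl]-4-hydroxy-2-oxobutyl}-4-hydroxy-2H-pyran-2-one F8.
- Activated MnO2 in CH2Cl2 oxidises the electron-rich benzylic alcohol to the C2 ketone of 8.

Step 6.
- What may go wrong: slow hydrogenolysis of a polar, sulfur-bearing salt; over-reduction of the C2–C3 double bond on long exposure; hydrolytic loss of the sulfate once the acid form is released.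
- Fallback: it carries the sulfate as a neutral protected diester, sets out from 11 and comes back at 15.
- 2,2,2-Trichloroethyl chlorosulfate, Et3N and DMAP in THF convert the 7-hydroxyl into the chromatographable 3-(benzyloxy)-2-[4-(benzyloxy)phenyl]-5-hydroxy-4-oxo-4H-chromen-7-yl 2,2,2-trichloroethyl sulfate F9.
- Transfer hydrogenolysis (10% Pd/C, HCO2NH4, MeOH) removes the trichloroethyl group and both benzyl ethers in one operation and gives ammonium kaempferol 7-sulfate F10.
- The same cold treatment with one equivalent of HCl converts this salt into 15.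

**Further compounds**
F1 | step 4 | 2-(benzyloxy)-1-(2,4,6-trihydroxyphenyl)ethan-1-one | O=C(COCc1ccccc1)c1c(O)cc(O)cc1O
F2 | step 4 | 2-[(benzyloxy)acetyl]benzene-1,3,5-triyl tris[4-(benzyloxy)benzoate] | O=C(COCc1ccccc1)c1c(OC(=O)c2ccc(OCc3ccccc3)cc2)cc(OC(=O)c2ccc(OCc3ccccc3)cc2)cc1OC(=O)c1ccc(OCc2ccccc2)cc1
F3 | step 4 | 4-{2-(benzyloxy)-3-[4-(benzyloxy)phenyl]-3-oxopropanoyl}-5-hydroxybenzene-1,3-diyl bis[4-(benzyloxy)benzoate] (racemic) | O=C(c1ccc(OCc2ccccc2)cc1)C(OCc1ccccc1)C(=O)c1c(O)cc(OC(=O)c2ccc(OCc3ccccc3)cc2)cc1OC(=O)c1ccc(OCc2ccccc2)cc1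
F4 | step 4 | 3-(benzyloxy)-2-[4-(benzyloxy)phenyl]-4-oxo-4H-chromene-5,7-diyl bis[4-(benzyloxy)benzoate] | O=c1c(OCc2ccccc2)c(-c2ccc(OCc3ccccc3)cc2)oc2cc(OC(=O)c3ccc(OCc4ccccc4)cc3)cc(OC(=O)c3ccc(OCc4ccccc4)cc3)c12
F5 | step 3 | methyl 2-(benzyloxy)-3-[4-(benzyloxy)phenyl]-3-hydroxypropanoate (racemic diastereomer mixture) | COC(=O)C(OCc1ccccc1)C(O)c1ccc(OCc2ccccc2)cc1
F6 | step 3 | methyl 2-(benzyloxy)-3-[4-(benzyloxy)phenyl]-3-[(triethylsilyl)oxy]propanoate (racemic diastereomer mixture) | COC(=O)C(OCc1ccccc1)C(O[Si](CC)(CC)CC)c1ccc(OCc2ccccc2)cc1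
F7 | step 3 | 6-{3-(benzyloxy)-4-[4-(benzyloxy)phenyl]-2-oxo-4-[(triethylsilyl)oxy]butyl}-4-hydroxy-2H-pyran-2-one (racemic diastereomer mixture) | O=C(CC1=CC(O)=CC(=O)O1)C(OCc1ccccc1)C(O[Si](CC)(CC)CC)c1ccc(OCc2ccccc2)cc1
F8 | step 3 | 6-{3-(benzyloxy)-4-[4-(benzyloxy)phenyl]-4-hydroxy-2-oxobutyl}-4-hydroxy-2H-pyran-2-one (racemic diastereomer mixture) | O=C(CC1=CC(O)=CC(=O)O1)C(OCc1ccccc1)C(O)c1ccc(OCc2ccccc2)cc1
F9 | step 6 | 3-(benzyloxy)-2-[4-(benzyloxy)phenyl]-5-hydroxy-4-oxo-4H-chromen-7-yl 2,2,2-trichloroethyl sulfate | O=c1c(OCc2ccccc2)c(-c2ccc(OCc3ccccc3)cc2)oc2cc(OS(=O)(=O)OCC(Cl)(Cl)Cl)cc(O)c12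
F10 | step 6 | ammonium kaempferol 7-sulfate | O=c1c(O)c(-c2ccc(O)cc2)oc2cc(OS(=O)(=O)[O-])cc(O)c12.[NH4+]
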